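# Two-directional vinylketene–ynol ether annulation route to the methylene-bridged acylphloroglucinol trimer 22

## The problem

Compound 22 has a central aromatic ring A, a butyrylphloroglucinol, whose two ring carbons meta to the butyryl group each carry a CH2 bridge to an identical ring B, a 2-butyryl-4,4-dimethylcyclohexane-1,3,5-trione drawn as its bis-enol. Ring B is numbered here C1 (butyryl-bearing), C2 (oxygenated carbon next to the quaternary centre), C3 (CMe2), C4 (oxygenated), C5 (bridge-bearing) and C6 (oxygenated carbon between C5 and C1). The molecule has no stereocentre and a mirror plane through ring A, so nothing but regiochemistry has to be controlled, both rings B can be made in the same operation, and the enol tautomers interconvert freely. The hard part is ring B: a ring that cannot aromatize, with a quaternary gem-dimethyl carbon between two oxygenated carbons and three different carbon substituents in fixed positions around it. The delicate parts are the acidic enols and phenols and, above all, the two bridges: an ArCH2 group on a triketone enolate carbon is lost by retro-Michael or ipso-substitution pathways under base or strong acid, which scrambles methylene-bridged acylphloroglucinols. C-alkylation and C-acylation at the polyphenol stage add O-versus-C and over-reaction problems, so the bridges are best built early, at the level of ethers, and the free triketones released only at the end. The enabling feature is that ring B, written as its 4,6-bis(enol ether), is a 6,6-dimethylcyclohexa-2,4-dienone with oxygen on the alternate carbons C2, C4 and C6. That is exactly the ring a dienylketene gives by 6-electron electrocyclization when its far terminus is a CMe2 group.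

## Retrosynthesis

**22 to 21.** The last disconnection removes no carbon. The seven O–alkyl bonds of 21 are cut: three aryl methyl ethers on ring A and two ethyl enol ethers on each ring B. Keeping every acidic oxygen alkylated until the final step means no earlier step meets a phenol, an enol or a base-labile bridge. The forward reaction needs one reagent that dealkylates both ether classes without ionizing the bridges; BBr3 at low temperature is the candidate.

**21 to 20 to 19.** The two ring-B butyryl carbonyls are traced back to carbinols (20) and then to their silyl ethers (19); the C1–side-chain bond is not cut. The neighbouring cut, C-acylation of C1 on a finished ring B, would need free enols and would put the bridges at risk. The oxidation-level change is also dictated by the key step: an alkyne carrying an acyl group is electron-poor and will not add to a ketene, whereas its silyloxyalkyl counterpart will. The forward steps need a buffered fluoride and a mild oxidant that leave the enol ethers alone. The carbinol stereocentres disappear on oxidation, so they need no control.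

**19 to 11 and 15 (key disconnection).** In each ring B the bonds C1–C2, C5–C6 and C2–C3 are cut. C1 and C6 leave with their substituents as the ynol ether 15, of which one molecule is needed per arm. The remaining carbons C2, C5, C4 and C3 are folded, through a C2–C5 bond, into a 3-ethoxy-4,4-dimethylcyclobutenone arm of 11. Two neighbouring cuts are the C1–C6 Claisen bond and the two C3–methyl bonds (gem-dimethylation of an aromatic ring); the present cut has three points in its favour:
- the quaternary carbon arrives complete inside the four-membered ring and cannot be over- or under-alkylated;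
- the ring forms under neutral, reagent-free heating;
- the bridges are already in place at a stage with no phenol or enol.

Both rings B and six skeletal bonds are removed at once, leaving a bis(cyclobutenone) and a six-carbon alkyne. The forward reaction must open the cyclobutenones at a temperature the ynol ether survives, add the alkyne with the right orientation, and do so on both arms.

**11 to 8 and 10.** Each cyclobutenone is cut at C2–C5 and C3–C4, giving the ynol ether arms of 8 and two molecules of dimethylketene 10, generated from acid chloride 9. The C(=O)–CMe2 unit (C2–C3) comes intact from 9. Attaching a substituent to the vinylic carbon of a preformed alkoxycyclobutenone is not a dependable reaction, whereas the orientation of ketene–alkoxyalkyne cycloaddition is fixed by polarity. The forward step needs a disubstituted ketene to add to an internal ynol ether, twice.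

**8 to 4 and 5.** The two benzylic CH2–C(sp) bonds are cut, so that two molecules of ethoxyacetylene 5 are joined to dibromide 4. The textbook neighbour, SN2 alkylation of lithium ethoxyacetylide 6, would expose the ring-A ketone and the acidic benzylic–propargylic protons to a strong base. A palladium-catalysed coupling of the zinc acetylide 7, made from 5 through 6, is therefore chosen. It must couple twice without isomerizing the products to allenyl ethers.

**4 to 3 to 1 and 2.** The two Ar–CH2 bonds (bromomethylation) and the Ar–acyl bond (Friedel–Crafts acylation) are cut, in that order. Acylating first fills one ring position, so that after bromomethylation the ring of 4 is hexasubstituted and its benzylic bromides cannot alkylate a free ring position. It also puts the ring-A butyryl group in place before any bridge exists. Acylating ring A at the end, on the unmasked trimer, would be worse: four enols would compete for the acylating agent and the Lewis acid would threaten the bridges. The price is that the hindered aryl ketone must survive steps 2 to 10, which shapes the choice of the zinc reagent.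

**15 to 14 to 5 and 12.** The carbinol C–C(sp) bond is cut to ethoxyacetylene 5, used as its bromomagnesium acetylide 13, and butanal 12, and the alcohol 14 is silylated. Both steps are standard; the only demand is that the alkoxypropargylic alcohol never meets strong acid.

## Roads not taken

**Alternative 1:** The cut is in ring A, at the two bonds joining the hydroxyl-bearing carbon between the bridges to its neighbours. That carbon becomes a one-carbon electrophile and the rest a linear diketone, 1,7-bis(2,4,6-trimethoxyphenyl)heptane-3,5-dione A2. In the forward direction, triply deprotonated A2 would be acylated at one terminal α-carbon by a carbonate diester. The other terminal carbanion would close onto the new ester and, after enolization, give 2,4-bis(2,4,6-trimethoxybenzyl)benzene-1,3,5-triol A1.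
- Merits: the bridges come for free as the chain ends of a saturated curcuminoid, no benzylic halide is needed, and polyanion acylation–cyclization is established enolate chemistry with cheap reagents.
- Weak points: A1 contains three aromatic phloroglucinol rings and no ring B. Each outer ring would still have to be demethylated, acylated once and C-methylated twice at a single carbon. Ring A, the most nucleophilic ring, would have to accept exactly one butyryl group and no methyl group. This is a selectivity contest among three similar rings in a base-labile bridged polyphenol, and the quaternary carbon, the real difficulty, is untouched by the key step.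
- Comparison: this road is better on precedent and cost of its key step. The chosen plan sets against it that no C–C bond remains to be made after step 7 and that ring B is never aromatic, so no dearomatizing methylation is needed.

**Alternative 2:** The cut is again in ring A: the butyryl-bearing carbon and its ethoxy-bearing neighbour are taken out as an alkyne. In the forward direction 1-methoxy-3-(tert-butyldimethylsilyloxy)-2,4-bis(2,4,6-trimethoxybenzyl)cyclohexa-1,3-diene A4 would add 1-ethoxyhex-1-yn-3-one A5 in a Diels–Alder reaction. Expulsion of the two-carbon bridge as a volatile alkene (Alder–Rickert) would leave 1-[2-ethoxy-4-hydroxy-6-methoxy-3,5-bis(2,4,6-trimethoxybenzyl)phenyl]butan-1-one A3.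
- Merits: the orientation is fixed by matched polarization of a push–pull alkyne and a dioxygenated diene, the butyryl group enters in the ring-forming step, the three ring-A oxygens emerge differentiated, and the reaction class is well known. In reliability of the key step this road is better than the chosen plan, whose cascade is untested.
- Weak points: the effort goes into the easy ring, since a butyrylated ring A is available in one step (3 from 1 and 2). A4 needs a doubly benzylated cyclohexane-1,3-dione and two regiodefined enolizations. As in alternative 1, the outer rings remain aromatic trimethyl ethers, so rings B must still be made by demethylation, acylation and gem-dimethylation on a bridged polyphenol.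
- Comparison: the chosen plan answers the known-chemistry advantage by spending its one uncertain step on the part of the molecule that is hard.

**Alternative 3:** The cut is the C1–C6 bond of each ring B, which unrolls the ring into a 2-benzyl-4,4-dimethyl-3,5,7-trioxo ester. The precursor is dimethyl 2,2'-[(2,4,6-trimethoxy-1,3-phenylene)bis(methylene)]bis(4,4-dimethyl-3,5,7-trioxodecanoate) A7. With one equivalent of a silylamide base per arm, the diketonate at C1 would attack the methyl ester and close both rings, giving 2,4-bis(butyrylfilicinylmethyl)-1,3,5-trimethoxybenzene A6.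
- Merits: the closure mirrors the biosynthetic Claisen cyclization and has precedent in polyketide-type ring closures. The butyryl groups and the CMe2 unit are already in the chain, no redox adjustment is needed, and rings B appear directly as free triketones. After its key step this road is shorter than the chosen one and needs no new reaction.
- Weak points: A7 is the problem. Each arm has a non-enolizable 1,3-diketone flanking CMe2, the classic substrate for retro-Claisen cleavage by the alkoxide the cyclization itself releases. Each arm also has several sites of similar acidity, a stabilized and therefore weak diketonate nucleophile, and competing O-acylation to pyranones. Two such chains must be assembled and closed on one molecule. A6 also lacks the ring-A butyryl group, so it needs the late Friedel–Crafts acylation that the chosen plan avoids.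
- Comparison: the chosen plan's precursor 11 is assembled by two cycloadditions and contains no polycarbonyl chain, and the sensitive triketones first appear in the last step.

Key step: step 7

## Route

Remark: 22 is drawn as one enol tautomer of a rapidly equilibrating set; the route delivers the compound, not a particular tautomer.

Remark: 15 is used as the racemate; its carbinol centres are oxidized away in step 9, so 19 and 20 are carried as mixtures of diastereomers.

Remark: steps 3, 4 and 7 are twofold reactions on a symmetrical substrate; each consumes two molecules of its small partner, and the second molecule is entered under "Reagents that add atoms".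

Step 1
Reactants: 1 1,3,5-trimethoxybenzene; 2 butanoyl chloride
Product: 3 1-(2,4,6-trimethoxyphenyl)butan-1-one
Conditions: AlCl3, CH2Cl2, 0 °C
Reagents that add atoms: none
Why: Friedel–Crafts acylation; all three ring positions are equivalent and strongly activated, the acyl group deactivates the ring against a second acylation, and the low temperature avoids AlCl3-induced cleavage of the methoxy groups ortho to the new ketone.

Step 2
Reactants: 3 1-(2,4,6-trimethoxyphenyl)butan-1-one
Product: 4 1-[3,5-bis(bromomethyl)-2,4,6-trimethoxyphenyl]butan-1-one
Conditions: (CH2O)n, 33% HBr in AcOH, 25 to 45 °C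
Reagents that add atoms: formaldehyde (as paraformaldehyde), C=O; hydrogen bromide, Br
Why: Twofold bromomethylation (Blanc-type haloalkylation); both free positions are still ortho or para to three methoxy groups and the acyl group, twisted out of plane, deactivates only weakly, and haloalkylation of polyalkoxybenzenes up to full substitution is standard, the hexasubstituted product having no free ring position for self-alkylation.

Step 3
Reactants: 4 1-[3,5-bis(bromomethyl)-2,4,6-trimethoxyphenyl]butan-1-one; 5 ethoxyacetylene
Product: 8 1-[3,5-bis(3-ethoxyprop-2-yn-1-yl)-2,4,6-trimethoxyphenyl]butan-1-one, via lithium ethoxyacetylide 6 (not isolated), via bromo(ethoxyethynyl)zinc 7 (not isolated)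
Conditions: 5 (2.4 equiv), n-BuLi, THF, −78 °C; ZnBr2, −78 to 0 °C; then 4, PdCl2(DPEphos) (5 mol %), 23 °C
Reagents that add atoms: ethoxyacetylene (second equivalent of 5), C#COCC
Why: Negishi benzyl–alkynyl cross-coupling on both arms; each benzylic bromide adds oxidatively to zerovalent palladium, the alkynylzinc bromide transmetalates and reductive elimination forms the CH2–C(sp) bond, the zinc reagent being too weakly basic to attack or enolize the aryl ketone or to isomerize the product to an allenyl ether.

Step 4
Reactants: 8 1-[3,5-bis(3-ethoxyprop-2-yn-1-yl)-2,4,6-trimethoxyphenyl]butan-1-one; 9 2-methylpropanoyl chloride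
Product: 11 1-{3,5-bis[(2-ethoxy-3,3-dimethyl-4-oxocyclobut-1-en-1-yl)methyl]-2,4,6-trimethoxyphenyl}butan-1-one, via dimethylketene 10 (not isolated)
Conditions: 9 (excess, slow addition), Et3N, CH2Cl2, 0 to 40 °C
Reagents that add atoms: 2-methylpropanoyl chloride (second equivalent of 9), CC(C)C(Cl)=O
Why: [2+2] cycloaddition of a ketene with a 1-alkoxyalkyne, once on each arm; the ketene carbonyl carbon bonds to the alkyne carbon β to oxygen and the CMe2 carbon to the ethoxy-bearing carbon, which gives the 3-ethoxy-4,4-dimethylcyclobutenone orientation on both arms, and the aryl ketone is inert to the ketene.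

Step 5
Reactants: 5 ethoxyacetylene; 12 butanal
Product: 14 (±)-1-ethoxyhex-1-yn-3-ol, via bromo(ethoxyethynyl)magnesium 13 (not isolated)
Conditions: 5, EtMgBr, THF, 0 to 23 °C; 12, 0 °C; then sat. aq NH4Cl, 0 °C
Reagents that add atoms: none
Why: Addition of an alkynyl Grignard reagent to an aldehyde; ethylmagnesium bromide deprotonates the terminal alkyne and the acetylide adds to butanal, the carbinol centre is formed without control, which is acceptable because it is oxidized in step 9, and the cold, only weakly acidic ammonium chloride quench does not trigger Meyer–Schuster rearrangement.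

Step 6
Reactants: 14 (±)-1-ethoxyhex-1-yn-3-ol
Product: 15 (±)-tert-butyl[(1-ethoxyhex-1-yn-3-yl)oxy]dimethylsilane
Conditions: TBSCl, imidazole, DMF, 0 to 23 °C
Reagents that add atoms: tert-butyldimethylsilyl chloride, CC(C)(C)[Si](C)(C)Cl
Why: Silyl ether formation under basic conditions, which keeps the acid-labile alkoxypropargylic alcohol intact and removes the hydroxyl group that would otherwise trap the ketenes of step 7.

Step 7
Reactants: 11 1-{3,5-bis[(2-ethoxy-3,3-dimethyl-4-oxocyclobut-1-en-1-yl)methyl]-2,4,6-trimethoxyphenyl}butan-1-one; 15 (±)-tert-butyl[(1-ethoxyhex-1-yn-3-yl)oxy]dimethylsilane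
Product: 19 1-{3,5-bis[(5-{1-[tert-butyl(dimethyl)silyloxy]butyl}-2,6-diethoxy-3,3-dimethyl-4-oxocyclohexa-1,5-dien-1-yl)methyl]-2,4,6-trimethoxyphenyl}butan-1-one (mixture of diastereomers), via bis(vinylketene) 16 (not isolated), via bis(4-alkenylcyclobutenone) 17 (not isolated), via bis(dienylketene) 18 (not isolated)
Conditions: 15 (4 equiv, in portions), toluene, 100 °C, sealed tube, argon
Reagents that add atoms: tert-butyl[(1-ethoxyhex-1-yn-3-yl)oxy]dimethylsilane (second equivalent of 15), CCCC(O[Si](C)(C)C(C)(C)C)C#COCC
Why: Proposed new method: at about 100 °C each 4,4-dimethylcyclobutenone of 11 should open by conrotatory 4-electron electrocyclic ring opening (breaking C2–C3, ring B numbering) to vinylketene 16, whose ketene C=C adds one molecule of the electron-rich ynol ether 15 in a [2+2] cycloaddition that forms C1–C2 and C5–C6 and gives the 4-alkenylcyclobutenone 17. A second 4-electron opening, which breaks the old C2–C5 bond, gives dienylketene 18, and each ring B then closes by disrotatory 6-electron electrocyclization of the ketene carbon C2 onto the CMe2 terminus C3. The closest known reaction type is the thermal benzannulation of cyclobutenones with alkoxy- or siloxyalkynes, which passes through the same three kinds of intermediate and ends by tautomerization to a phenol; here C3 carries two methyl groups and no hydrogen, so the cascade must stop at the 6,6-dimethylcyclohexa-2,4-dienone. Closure of a dienylketene onto a fully substituted terminus has its own analogy in the thermal re-closure of the ketenes formed on irradiation of 6,6-disubstituted cyclohexa-2,4-dienones. No stereocentre is formed in the rings; the two silyloxy carbinol centres come unchanged from racemic 15, so 19 is expected as a diastereomer mixture that converges at 21. The step needs regioselectivity in the [2+2] addition, and the polarity of the partners secures it: the alkyne carbon β to oxygen is the nucleophile and bonds to the ketene carbonyl carbon, which places the masked butyryl carbon at C1 and the ethoxy group at C6. It also needs the alkenyl group of 17 to rotate inward; because cyclobutenone opening is reversible, the unproductive rotamer can return to 17 and drain through the productive one. An excess of 15 favours the bimolecular step on both arms, and the temperature is held below the range in which ethyl ynol ethers lose ethylene.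

Step 8
Reactants: 19 the bis(silyl ether) from step 7
Product: 20 1-{3,5-bis[(2,6-diethoxy-5-(1-hydroxybutyl)-3,3-dimethyl-4-oxocyclohexa-1,5-dien-1-yl)methyl]-2,4,6-trimethoxyphenyl}butan-1-one (mixture of diastereomers)
Conditions: Bu4NF, AcOH, THF, 0 to 23 °C
Reagents that add atoms: none
Why: Fluoride-mediated desilylation; buffering with acetic acid keeps the medium near neutral, so the enol ethers are not hydrolysed and the allylic carbinols next to them are not ionized.

Step 9
Reactants: 20 the diol from step 8
Product: 21 1-{3,5-bis[(5-butanoyl-2,6-diethoxy-3,3-dimethyl-4-oxocyclohexa-1,5-dien-1-yl)methyl]-2,4,6-trimethoxyphenyl}butan-1-one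
Conditions: Dess–Martin periodinane, pyridine, CH2Cl2, 0 to 23 °C
Reagents that add atoms: none
Why: Dess–Martin oxidation of secondary allylic alcohols to ketones under buffered, non-aqueous conditions; both carbinol centres disappear, so the diastereomer mixture converges to one compound.

Step 10
Reactants: 21 the hepta-O-alkyl triketone from step 9
Product: 22 1-{3,5-bis[(5-butanoyl-2,4-dihydroxy-3,3-dimethyl-6-oxocyclohexa-1,4-dien-1-yl)methyl]-2,4,6-trihydroxyphenyl}butan-1-one (target)
Conditions: BBr3 (excess), CH2Cl2, −78 to 0 °C; then H2O
Reagents that add atoms: none
Why: Lewis acid ether cleavage; BBr3 coordinates each ether oxygen and bromide removes the alkyl group by SN2, the four vinylogous ethyl esters and the two methoxy groups ortho to the aryl ketone reacting fastest, and aqueous work-up hydrolyses the boron enolates and aryl borates to the free enols and phenols of 22.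

## Compound list

1 | 1,3,5-trimethoxybenzene | COc1cc(OC)cc(OC)c1 | starting material
2 | butanoyl chloride | CCCC(Cl)=O | starting material
3 | 1-(2,4,6-trimethoxyphenyl)butan-1-one | CCCC(=O)c1c(OC)cc(OC)cc1OC | intermediate
4 | 1-[3,5-bis(bromomethyl)-2,4,6-trimethoxyphenyl]butan-1-one | CCCC(=O)c1c(OC)c(CBr)c(OC)c(CBr)c1OC | intermediate
5 | ethoxyacetylene (ethoxyethyne) | C#COCC | starting material
6 | lithium ethoxyacetylide (not isolated) | [Li]C#COCC | intermediate
7 | bromo(ethoxyethynyl)zinc (not isolated) | Br[Zn]C#COCC | intermediate
8 | 1-[3,5-bis(3-ethoxyprop-2-yn-1-yl)-2,4,6-trimethoxyphenyl]butan-1-one | CCCC(=O)c1c(OC)c(CC#COCC)c(OC)c(CC#COCC)c1OC | intermediate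
9 | 2-methylpropanoyl chloride | CC(C)C(Cl)=O | starting material
10 | dimethylketene (not isolated) | CC(C)=C=O | intermediate
11 | 1-{3,5-bis[(2-ethoxy-3,3-dimethyl-4-oxocyclobut-1-en-1-yl)methyl]-2,4,6-trimethoxyphenyl}butan-1-one (each arm a 3-ethoxy-4,4-dimethylcyclobut-2-en-1-one joined through C2) | CCCC(=O)c1c(OC)c(CC2=C(OCC)C(C)(C)C2=O)c(OC)c(CC2=C(OCC)C(C)(C)C2=O)c1OC | intermediate
12 | butanal | CCCC=O | starting material
13 | bromo(ethoxyethynyl)magnesium (not isolated) | Br[Mg]C#COCC | intermediate
14 | (±)-1-ethoxyhex-1-yn-3-ol | CCCC(O)C#COCC | intermediate
15 | (±)-tert-butyl[(1-ethoxyhex-1-yn-3-yl)oxy]dimethylsilane | CCCC(O[Si](C)(C)C(C)(C)C)C#COCC | intermediate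
16 | bis(vinylketene): 1-{3,5-bis[3-ethoxy-4-methyl-2-(oxomethylidene)pent-3-en-1-yl]-2,4,6-trimethoxyphenyl}butan-1-one (not isolated) | CCCC(=O)c1c(OC)c(CC(=C=O)C(OCC)=C(C)C)c(OC)c(CC(=C=O)C(OCC)=C(C)C)c1OC | intermediate
17 | bis(4-alkenylcyclobutenone): each arm a cyclobut-2-en-1-one with the silyloxybutyl group at C2, ethoxy at C3, and the benzylic CH2 and a 1-ethoxy-2-methylprop-1-enyl group at C4 (not isolated, stereoisomer mixture) | CCCC(=O)c1c(OC)c(CC2(C(OCC)=C(C)C)C(=O)C(C(CCC)O[Si](C)(C)C(C)(C)C)=C2OCC)c(OC)c(CC2(C(OCC)=C(C)C)C(=O)C(C(CCC)O[Si](C)(C)C(C)(C)C)=C2OCC)c1OC | intermediate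
18 | bis(dienylketene): each arm CH2–C(alkenyl)=C(OEt)–C(silyloxybutyl)=C=O, drawn as the productive isomer with the alkenyl group cis to the ketene arm (not isolated) | CCCC(=O)c1c(OC)c(C/C(C(OCC)=C(C)C)=C(OCC)/C(C(CCC)O[Si](C)(C)C(C)(C)C)=C=O)c(OC)c(C/C(C(OCC)=C(C)C)=C(OCC)/C(C(CCC)O[Si](C)(C)C(C)(C)C)=C=O)c1OC | intermediate
19 | 1-{3,5-bis[(5-{1-[tert-butyl(dimethyl)silyloxy]butyl}-2,6-diethoxy-3,3-dimethyl-4-oxocyclohexa-1,5-dien-1-yl)methyl]-2,4,6-trimethoxyphenyl}butan-1-one (diastereomer mixture) | CCCC(=O)c1c(OC)c(CC2=C(OCC)C(C)(C)C(=O)C(C(CCC)O[Si](C)(C)C(C)(C)C)=C2OCC)c(OC)c(CC2=C(OCC)C(C)(C)C(=O)C(C(CCC)O[Si](C)(C)C(C)(C)C)=C2OCC)c1OC | intermediate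
20 | 1-{3,5-bis[(2,6-diethoxy-5-(1-hydroxybutyl)-3,3-dimethyl-4-oxocyclohexa-1,5-dien-1-yl)methyl]-2,4,6-trimethoxyphenyl}butan-1-one (diastereomer mixture) | CCCC(=O)c1c(OC)c(CC2=C(OCC)C(C)(C)C(=O)C(C(O)CCC)=C2OCC)c(OC)c(CC2=C(OCC)C(C)(C)C(=O)C(C(O)CCC)=C2OCC)c1OC | intermediate
21 | 1-{3,5-bis[(5-butanoyl-2,6-diethoxy-3,3-dimethyl-4-oxocyclohexa-1,5-dien-1-yl)methyl]-2,4,6-trimethoxyphenyl}butan-1-one | CCCC(=O)c1c(OC)c(CC2=C(OCC)C(C)(C)C(=O)C(C(=O)CCC)=C2OCC)c(OC)c(CC2=C(OCC)C(C)(C)C(=O)C(C(=O)CCC)=C2OCC)c1OC | intermediate
22 | 1-{3,5-bis[(5-butanoyl-2,4-dihydroxy-3,3-dimethyl-6-oxocyclohexa-1,4-dien-1-yl)methyl]-2,4,6-trihydroxyphenyl}butan-1-one (no stereocentres) | CCCC(=O)C1=C(O)C(C)(C)C(O)=C(Cc2c(O)c(CC3=C(O)C(C)(C)C(O)=C(C(=O)CCC)C3=O)c(O)c(C(=O)CCC)c2O)C1=O | target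

## Step count and risk

Total steps: 10. Longest linear sequence: 8 steps (1, 2, 3, 4, 7, 8, 9, 10); steps 5 and 6 form a two-step side branch that joins at step 7.

**Step 7 (key step, proposed new method).** Three processes may compete.
- A [1,5]-hydrogen shift from a methyl group of the CMe2 terminus to the ketene carbon of 16, giving a dienal, may outrun the bimolecular cycloaddition.
- The donor-substituted cyclobutenone may open only at temperatures at which the ethyl ynol ether 15 fragments by retro-ene loss of ethylene.
- One arm may react and the other not, leaving mixed products.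

Fallback, by known chemistry: the classical assembly of this compound class, setting out from 3 and returning at 22. BBr3 in CH2Cl2 removes the three methyl groups of 3 to give 1-(2,4,6-trihydroxyphenyl)butan-1-one F1. Part of it is C,C-dimethylated at one ring carbon (MeI, NaOMe, MeOH) to give 2-butanoyl-3,5-dihydroxy-4,4-dimethylcyclohexa-2,5-dien-1-one F2. One equivalent of F1 and two of F2 are then joined with aqueous formaldehyde under dilute KOH at 0 to 23 °C, which forms both bridges and gives 22 directly. The coupling is statistical and 22 must be separated from homo-coupled products, but no protecting group is involved.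

**Step 3.** The benzylic–propargylic product may isomerize to an allenyl ether at palladium or under residual base. The ynol ethers may hydrate to esters during isolation, and the second coupling may lag behind the first. Fallback, setting out from 5, 9 and 4 and returning at 11, which also bypasses step 4:
- 5 and 9 with Et3N give 3-ethoxy-4,4-dimethylcyclobut-2-en-1-one F3 by the cycloaddition of step 4 on the parent ynol ether.
- Dilute aqueous HCl hydrolyses it to 3-hydroxy-4,4-dimethylcyclobut-2-en-1-one F4, the enol of 2,2-dimethylcyclobutane-1,3-dione.
- Its potassium salt (KOH, H2O) is C-benzylated twice by dibromide 4 to give 1-{3,5-bis[(2-hydroxy-3,3-dimethyl-4-oxocyclobut-1-en-1-yl)methyl]-2,4,6-trimethoxyphenyl}butan-1-one F5.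
- O-ethylation (Et3OBF4, i-Pr2NEt, CH2Cl2) gives 11. Only one enol ether can form, because the two carbonyls of each 2-substituted dione are equivalent.

**Step 2.** The second bromomethylation may stall on the acyl-deactivated ring. The strong acid may also cause aldol condensation of the ketone with formaldehyde, loss of an ortho methyl group, or deacylation. Fallback, setting out from 3 and returning at 4, which introduces the benzylic carbons at the aldehyde level:
- Twofold Rieche formylation (Cl2CHOMe, SnCl4, CH2Cl2) gives 5-butanoyl-2,4,6-trimethoxybenzene-1,3-dicarbaldehyde F6.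
- Aldehyde-selective reduction with NaBH(OAc)3, which leaves the hindered aryl ketone, gives 1-[3,5-bis(hydroxymethyl)-2,4,6-trimethoxyphenyl]butan-1-one F7.
- PBr3 in CH2Cl2 at 0 °C gives 4.

**Step 10.** The bridges may be cleaved or scrambled by Lewis acid or HBr while ring B still carries electron-donating ethoxy groups that stabilize a cation at the bridge carbon. The methoxy group between the two bridges may also be cleaved incompletely. Fallback, setting out from 21 and returning at 22, which separates the two ether classes by mechanism:
- 1 M HCl in THF at 23 °C hydrolyses the four vinylogous esters by addition–elimination of water, with no Lewis acid, giving 1-{3,5-bis[(5-butanoyl-2,4-dihydroxy-3,3-dimethyl-6-oxocyclohexa-1,4-dien-1-yl)methyl]-2,4,6-trimethoxyphenyl}butan-1-one F8. Its rings B are now electron-poor triketones that no longer support ionization at the bridge.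
- The three aryl methyl groups are then removed with iodotrimethylsilane generated from Me3SiCl and NaI in MeCN, followed by aqueous work-up, to give 22.

## Further compounds

F1 | step 7 | 1-(2,4,6-trihydroxyphenyl)butan-1-one | CCCC(=O)c1c(O)cc(O)cc1O
F2 | step 7 | 2-butanoyl-3,5-dihydroxy-4,4-dimethylcyclohexa-2,5-dien-1-one | CCCC(=O)C1=C(O)C(C)(C)C(O)=CC1=O
F3 | step 3 | 3-ethoxy-4,4-dimethylcyclobut-2-en-1-one | CCOC1=CC(=O)C1(C)C
F4 | step 3 | 3-hydroxy-4,4-dimethylcyclobut-2-en-1-one | OC1=CC(=O)C1(C)C
F5 | step 3 | 1-{3,5-bis[(2-hydroxy-3,3-dimethyl-4-oxocyclobut-1-en-1-yl)methyl]-2,4,6-trimethoxyphenyl}butan-1-one | CCCC(=O)c1c(OC)c(CC2=C(O)C(C)(C)C2=O)c(OC)c(CC2=C(O)C(C)(C)C2=O)c1OC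
F6 | step 2 | 5-butanoyl-2,4,6-trimethoxybenzene-1,3-dicarbaldehyde | CCCC(=O)c1c(OC)c(C=O)c(OC)c(C=O)c1OC
F7 | step 2 | 1-[3,5-bis(hydroxymethyl)-2,4,6-trimethoxyphenyl]butan-1-one | CCCC(=O)c1c(OC)c(CO)c(OC)c(CO)c1OC
F8 | step 10 | 1-{3,5-bis[(5-butanoyl-2,4-dihydroxy-3,3-dimethyl-6-oxocyclohexa-1,4-dien-1-yl)methyl]-2,4,6-trimethoxyphenyl}butan-1-one | CCCC(=O)c1c(OC)c(CC2=C(O)C(C)(C)C(O)=C(C(=O)CCC)C2=O)c(OC)c(CC2=C(O)C(C)(C)C(O)=C(C(=O)CCC)C2=O)c1OC
A1 | alternative 1 | 2,4-bis(2,4,6-trimethoxybenzyl)benzene-1,3,5-triol | Oc1cc(O)c(Cc2c(OC)cc(OC)cc2OC)c(O)c1Cc1c(OC)cc(OC)cc1OC
A2 | alternative 1 | 1,7-bis(2,4,6-trimethoxyphenyl)heptane-3,5-dione | COc1cc(OC)c(CCC(=O)CC(=O)CCc2c(OC)cc(OC)cc2OC)c(OC)c1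
A3 | alternative 2 | 1-[2-ethoxy-4-hydroxy-6-methoxy-3,5-bis(2,4,6-trimethoxybenzyl)phenyl]butan-1-one | CCCC(=O)c1c(OC)c(Cc2c(OC)cc(OC)cc2OC)c(O)c(Cc2c(OC)cc(OC)cc2OC)c1OCC
A4 | alternative 2 | 1-methoxy-3-(tert-butyldimethylsilyloxy)-2,4-bis(2,4,6-trimethoxybenzyl)cyclohexa-1,3-diene | COC1=C(Cc2c(OC)cc(OC)cc2OC)C(O[Si](C)(C)C(C)(C)C)=C(Cc2c(OC)cc(OC)cc2OC)CC1
A5 | alternative 2 | 1-ethoxyhex-1-yn-3-one | CCCC(=O)C#COCC
A6 | alternative 3 | 2,4-bis(butyrylfilicinylmethyl)-1,3,5-trimethoxybenzene | COc1cc(OC)c(CC2=C(O)C(C)(C)C(O)=C(C(=O)CCC)C2=O)c(OC)c1CC1=C(O)C(C)(C)C(O)=C(C(=O)CCC)C1=O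
A7 | alternative 3 | dimethyl 2,2'-[(2,4,6-trimethoxy-1,3-phenylene)bis(methylene)]bis(4,4-dimethyl-3,5,7-trioxodecanoate) | COc1cc(OC)c(CC(C(=O)OC)C(=O)C(C)(C)C(=O)CC(=O)CCC)c(OC)c1CC(C(=O)OC)C(=O)C(C)(C)C(=O)CC(=O)CCC
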